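**Plan**

Numbering used throughout: ring atoms C1–C10, with C1 = epoxide CH beside the ring CH2 C2, C3 = CH–OAng, C4(Me)–C5 = second epoxide, C6 = CH2, C7 = CH–isopropenyl, C8 = CH–OAc, C9 = CH–OAng, C10(Me) = partner of C1 in the first epoxide.
Cuts (retro order): the three ester C–O bonds; the C4–C5 epoxide back to the Z-alkene; the C1–C10 epoxide back to C1–OTs/C10–OH; the ring bond C1–C2 (aldol retron C1(OH)–C2–C3=O); then C2–C3, C1–C10 and C8–C9, which leaves C3–C8 as (S)-carvone cut between its carbonyl carbon and C6.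
Forward: the carvone ring is opened to a Z-enoate aldehyde, the chain is grown at C8 (C9, C10), at C10 (C1) and at C3 (C2), the ten-membered ring is closed at C1–C2, then the C1–C10 epoxide, the C4–C5 epoxide and the esters follow.
Enabling feature: C2 is the only CH2 between two oxygenated carbons, and both are backed by carbons without hydrogen: quaternary O-bearing C10 makes the C1 aldehyde non-enolisable and chelating, and the methyl-bearing alkene carbon C4 leaves C2 as the only α-position of the C3 ketone; the Z-alkene and the seven-membered disiloxane ring across O8/O9 fold the chain.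
Stereochemistry: C7 from (S)-carvone and Z-C4=C5 from its ring; C8/C9 from L-proline; C10 by Felkin–Anh addition; C1 by samarium chelation in the ring closure, inverted on epoxide closure; C3 by 1,3-anti hydride delivery from O1; C4/C5 by C3–OH-directed peracid epoxidation.

Key step: step 11

Remark: step 1 should give mainly the trans ketol 2; its C6 epimer is carried along because that carbon becomes the aldehyde carbon of 3. The acetal carbon of 9 and the carbinol carbon of 12 are epimer mixtures that disappear later.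

Step 1
Reactants: 1 (S)-carvone
Product: 2 (5R,6R)-6-hydroxy-2-methyl-5-(prop-1-en-2-yl)cyclohex-2-en-1-one
Conditions: KN(SiMe3)2, THF, −78 °C; then 2-(phenylsulfonyl)-3-phenyloxaziridine, −78 °C; aq. NH4Cl
Reagents that add atoms: 2-(phenylsulfonyl)-3-phenyloxaziridine, O=S(=O)(c1ccccc1)N1OC1c1ccccc1
Why: Kinetic deprotonation at C6 gives the cross-conjugated enolate, which the N-sulfonyloxaziridine hydroxylates (enolate α-hydroxylation) mainly anti to the isopropenyl group, the new carbinol centre being sacrificed in step 2.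

Step 2
Reactants: 2 (5R,6R)-6-hydroxy-2-methyl-5-(prop-1-en-2-yl)cyclohex-2-en-1-one
Product: 3 methyl (2Z,5R)-5-formyl-2,6-dimethylhepta-2,6-dienoate
Conditions: Pb(OAc)4, MeOH/benzene 1:1, 0 °C
Reagents that add atoms: methanol, CO
Why: Glycol-type oxidative cleavage of the α-ketol through its methyl hemiketal cuts the bond between carbonyl and carbinol carbon, giving ester C3 and aldehyde C8, while the ring-locked cis alkene becomes the Z-enoate C4=C5 and C7 is untouched.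

Step 3
Reactants: 3 methyl (2Z,5R)-5-formyl-2,6-dimethylhepta-2,6-dienoate; 4 hydroxyacetone
Product: 5 methyl (2Z,5R,6S,7S)-6,7-dihydroxy-2-methyl-8-oxo-5-(prop-1-en-2-yl)non-2-enoate
Conditions: L-proline (30 mol %), hydroxyacetone/DMSO 1:4, rt
Reagents that add atoms: none
Why: The proline enamine of hydroxyacetone adds through its hydroxylated carbon to the aldehyde re face in the hydrogen-bonded chair transition state (proline-catalysed direct aldol), which should give the anti diol with C8 and C9 both S under catalyst control.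

Step 4
Reactants: 5 methyl (2Z,5R,6S,7S)-6,7-dihydroxy-2-methyl-8-oxo-5-(prop-1-en-2-yl)non-2-enoate
Product: 6 methyl (2Z,5R)-5-[(6S,7S)-7-acetyl-2,2,4,4-tetra(propan-2-yl)-1,3,5,2,4-trioxadisilepan-6-yl]-2,6-dimethylhepta-2,6-dienoate
Conditions: (i-Pr2SiCl)2O, imidazole, DMF, 0 °C to rt
Reagents that add atoms: 1,3-dichloro-1,1,3,3-tetraisopropyldisiloxane, CC(C)[Si](Cl)(C(C)C)O[Si](Cl)(C(C)C)C(C)C
Why: The bifunctional silyl chloride bridges the vicinal diol as a seven-membered disiloxane (cyclic silyl protection), leaving O9 as a non-chelating silyl ether next to the ketone.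

Step 5
Reactants: 6 methyl (2Z,5R)-5-[(6S,7S)-7-acetyl-2,2,4,4-tetra(propan-2-yl)-1,3,5,2,4-trioxadisilepan-6-yl]-2,6-dimethylhepta-2,6-dienoate
Product: 8 methyl (2Z,5R)-5-{(6S,7S)-7-[(2R)-1,2-dihydroxypropan-2-yl]-2,2,4,4-tetra(propan-2-yl)-1,3,5,2,4-trioxadisilepan-6-yl}-2,6-dimethylhepta-2,6-dienoate, via β-hydroxysilane 7 (not isolated)
Conditions: ClMgCH2SiMe2(Oi-Pr), THF, −78 °C; then KF, KHCO3, 30% H2O2, THF/MeOH, rt
Reagents that add atoms: (isopropoxydimethylsilyl)methylmagnesium chloride, CC(C)O[Si](C)(C)C[Mg]Cl; hydrogen peroxide, OO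
Why: With O9 silylated and unable to chelate, the Grignard reagent should add to the C10 ketone in the Felkin–Anh sense (C9–O bond anti to the incoming carbon) faster than to the hindered enoate, and the Tamao oxidation then turns the C–Si bond into the C1 hydroxyl without change at carbon.

Step 6
Reactants: 8 methyl (2Z,5R)-5-{(6S,7S)-7-[(2R)-1,2-dihydroxypropan-2-yl]-2,2,4,4-tetra(propan-2-yl)-1,3,5,2,4-trioxadisilepan-6-yl}-2,6-dimethylhepta-2,6-dienoate
Product: 9 methyl (2Z,5R)-5-{(6S,7S)-7-[(4R)-2-(4-methoxyphenyl)-4-methyl-1,3-dioxolan-4-yl]-2,2,4,4-tetra(propan-2-yl)-1,3,5,2,4-trioxadisilepan-6-yl}-2,6-dimethylhepta-2,6-dienoate (both acetal epimers)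
Conditions: 4-MeOC6H4CH(OMe)2, PPTS (cat.), CH2Cl2, rt
Reagents that add atoms: 4-methoxybenzaldehyde dimethyl acetal, COc1ccc(C(OC)OC)cc1
Why: Acid-catalysed transacetalisation closes the five-membered 4-methoxybenzylidene acetal on the primary/tertiary 1,2-diol under conditions that leave the disiloxane intact.

Step 7
Reactants: 9 methyl (2Z,5R)-5-{(6S,7S)-7-[(4R)-2-(4-methoxyphenyl)-4-methyl-1,3-dioxolan-4-yl]-2,2,4,4-tetra(propan-2-yl)-1,3,5,2,4-trioxadisilepan-6-yl}-2,6-dimethylhepta-2,6-dienoate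
Product: 10 (2Z,5R)-5-{(6S,7S)-7-[(2R)-1-hydroxy-2-[(4-methoxyphenyl)methoxy]propan-2-yl]-2,2,4,4-tetra(propan-2-yl)-1,3,5,2,4-trioxadisilepan-6-yl}-2,6-dimethylhepta-2,6-dien-1-ol
Conditions: i-Bu2AlH (6 equiv), CH2Cl2, −78 to 0 °C; aq. potassium sodium tartrate
Reagents that add atoms: none
Why: i-Bu2AlH reduces the ester to the Z-allylic alcohol and, by binding the less hindered primary acetal oxygen, opens the acetal so that the 4-methoxybenzyl group stays on the tertiary O10 (regioselective reductive acetal opening).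

Step 8
Reactants: 10 (2Z,5R)-5-{(6S,7S)-7-[(2R)-1-hydroxy-2-[(4-methoxyphenyl)methoxy]propan-2-yl]-2,2,4,4-tetra(propan-2-yl)-1,3,5,2,4-trioxadisilepan-6-yl}-2,6-dimethylhepta-2,6-dien-1-ol
Product: 11 (2Z,5R)-5-{(6S,7S)-7-[(2R)-1-hydroxy-2-[(4-methoxyphenyl)methoxy]propan-2-yl]-2,2,4,4-tetra(propan-2-yl)-1,3,5,2,4-trioxadisilepan-6-yl}-2,6-dimethylhepta-2,6-dienal
Conditions: MnO2, CH2Cl2, rt
Reagents that add atoms: none
Why: MnO2 oxidises only the allylic primary alcohol (chemoselective allylic oxidation) under neutral conditions that should keep the Z-enal geometry and leave the saturated C1 hydroxyl.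

Step 9
Reactants: 11 (2Z,5R)-5-{(6S,7S)-7-[(2R)-1-hydroxy-2-[(4-methoxyphenyl)methoxy]propan-2-yl]-2,2,4,4-tetra(propan-2-yl)-1,3,5,2,4-trioxadisilepan-6-yl}-2,6-dimethylhepta-2,6-dienal
Product: 12 (3Z,6R)-1-bromo-6-{(6S,7S)-7-[(2R)-1-hydroxy-2-[(4-methoxyphenyl)methoxy]propan-2-yl]-2,2,4,4-tetra(propan-2-yl)-1,3,5,2,4-trioxadisilepan-6-yl}-3,7-dimethylocta-3,7-dien-2-ol (both C2 epimers)
Conditions: BrCH2I, MeLi·LiBr (3.2 equiv), THF, −78 °C; AcOH, −78 °C
Reagents that add atoms: bromoiodomethane, BrCI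
Why: Iodine–lithium exchange makes bromomethyllithium in the presence of the aldehyde, to which it adds 1,2 faster than it decomposes (halomethyllithium addition), and the cold acidic quench keeps the bromohydrin from closing to an epoxide.

Step 10
Reactants: 12 (3Z,6R)-1-bromo-6-{(6S,7S)-7-[(2R)-1-hydroxy-2-[(4-methoxyphenyl)methoxy]propan-2-yl]-2,2,4,4-tetra(propan-2-yl)-1,3,5,2,4-trioxadisilepan-6-yl}-3,7-dimethylocta-3,7-dien-2-ol
Product: 13 (2S)-2-{(6S,7S)-6-[(3R,5Z)-8-bromo-2,6-dimethyl-7-oxoocta-1,5-dien-3-yl]-2,2,4,4-tetra(propan-2-yl)-1,3,5,2,4-trioxadisilepan-7-yl}-2-[(4-methoxyphenyl)methoxy]propanal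
Conditions: DMP (1,1,1-triacetoxy-1,1-dihydro-1,2-benziodoxol-3(1H)-one, 3 equiv), NaHCO3, CH2Cl2, 0 °C to rt
Reagents that add atoms: none
Why: The Dess–Martin oxidation converts the secondary bromohydrin into the bromomethyl ketone and the primary alcohol into the non-enolisable aldehyde in one buffered operation.

Step 11
Reactants: 13 (2S)-2-{(6S,7S)-6-[(3R,5Z)-8-bromo-2,6-dimethyl-7-oxoocta-1,5-dien-3-yl]-2,2,4,4-tetra(propan-2-yl)-1,3,5,2,4-trioxadisilepan-7-yl}-2-[(4-methoxyphenyl)methoxy]propanal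
Product: 14 (1S,4Z,7R,8S,9S,10R)-1-hydroxy-10-[(4-methoxyphenyl)methoxy]-4,10-dimethyl-7-(prop-1-en-2-yl)-8,9-[(1,1,3,3-tetraisopropyldisiloxane-1,3-diyl)bis(oxy)]cyclodec-4-en-3-one (ring locants as in the plan)
Conditions: SmI2 (2.5 equiv), THF, −78 °C, slow addition of 13 (final 2 mM); aq. NH4Cl
Reagents that add atoms: none
Why: Two single-electron transfers from SmI2 cleave the C2–Br bond and give the oxygen-bound trivalent samarium dienolate, which adds through C2 to the aldehyde carbon C1 in a closed chair-like transition state held together by samarium. The closest known reaction type is the SmI2-mediated intramolecular Reformatsky (reductive aldol) closure of medium and large rings from formyl-tethered α-halo carbonyl compounds. The ten-membered carbocycle closes in the 10-(enolendo)-exo-trig mode, with the existing seven-membered disiloxane ring cis-fused to it. The new stereocentre C1 is controlled by the five-membered chelate of trivalent samarium between the aldehyde oxygen and the benzylic ether oxygen on C10 (Cram chelate), so C2 should arrive on the face carrying the C10 methyl group and anti to C9, giving 1S. The step needs a single enolate, reduction of the C–Br bond before the aldehyde, and closure before dimerisation: the enolate is born at the brominated carbon and cannot move (C4 has no hydrogen, C10 is quaternary), the α-bromo ketone is reduced far faster than an aldehyde at −78 °C, and slow addition at high dilution together with the Z-alkene and the disiloxane ring favours the intramolecular path.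

Step 12
Reactants: 14 (1S,4Z,7R,8S,9S,10R)-1-hydroxy-10-[(4-methoxyphenyl)methoxy]-4,10-dimethyl-7-(prop-1-en-2-yl)-8,9-[(1,1,3,3-tetraisopropyldisiloxane-1,3-diyl)bis(oxy)]cyclodec-4-en-3-one
Product: 15 (1S,3S,4Z,7R,8S,9S,10R)-10-[(4-methoxyphenyl)methoxy]-4,10-dimethyl-7-(prop-1-en-2-yl)-8,9-[(1,1,3,3-tetraisopropyldisiloxane-1,3-diyl)bis(oxy)]cyclodec-4-ene-1,3-diol
Conditions: Me4NBH(OAc)3, MeCN/AcOH 1:1, −30 °C
Reagents that add atoms: none
Why: Exchange of the C1 hydroxyl onto boron gives an alkoxy(diacetoxy)borohydride that delivers hydride to the C3 ketone through a six-membered chair (Evans–Saksena reduction), which should set C3 as S, 1,3-anti to C1, with 1,2-selectivity on the enone.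

Step 13
Reactants: 15 (1S,3S,4Z,7R,8S,9S,10R)-10-[(4-methoxyphenyl)methoxy]-4,10-dimethyl-7-(prop-1-en-2-yl)-8,9-[(1,1,3,3-tetraisopropyldisiloxane-1,3-diyl)bis(oxy)]cyclodec-4-ene-1,3-diol
Product: 16 (1S,3S,4Z,7R,8S,9S,10R)-4,10-dimethyl-7-(prop-1-en-2-yl)-8,9-[(1,1,3,3-tetraisopropyldisiloxane-1,3-diyl)bis(oxy)]cyclodec-4-ene-1,3,10-triol
Conditions: MgBr2·OEt2, Me2S, CH2Cl2, rt
Reagents that add atoms: none
Why: MgBr2, held by the neighbouring hydroxyl, activates the tertiary 4-methoxybenzyl ether and Me2S captures the benzyl cation (Lewis acid/soft nucleophile ether cleavage), so the ether is removed without an oxidant that could tie the C1 hydroxyl into an acetal.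

Step 14
Reactants: 16 (1S,3S,4Z,7R,8S,9S,10R)-4,10-dimethyl-7-(prop-1-en-2-yl)-8,9-[(1,1,3,3-tetraisopropyldisiloxane-1,3-diyl)bis(oxy)]cyclodec-4-ene-1,3,10-triol
Product: 18 (1R,3S,4Z,7R,8S,9S,10R)-1,10-epoxy-4,10-dimethyl-7-(prop-1-en-2-yl)-8,9-[(1,1,3,3-tetraisopropyldisiloxane-1,3-diyl)bis(oxy)]cyclodec-4-en-3-ol, via tosylate 17 (not isolated)
Conditions: Bu2SnO (10 mol %), TsCl, Et3N, CH2Cl2, rt; then K2CO3, MeOH, rt
Reagents that add atoms: none
Why: The tin acetal forms on the 1,2-diol and activates its secondary oxygen, so sulfonylation should occur at O1 rather than at the isolated C3 hydroxyl (tin-mediated regioselective sulfonylation), and base then closes the epoxide by SN2 attack of the C10 oxygen on C1 with inversion, placing C2 cis to C9.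

Step 15
Reactants: 18 (1R,3S,4Z,7R,8S,9S,10R)-1,10-epoxy-4,10-dimethyl-7-(prop-1-en-2-yl)-8,9-[(1,1,3,3-tetraisopropyldisiloxane-1,3-diyl)bis(oxy)]cyclodec-4-en-3-ol
Product: 19 (1R,3S,4R,5S,7R,8S,9S,10R)-1,10:4,5-diepoxy-4,10-dimethyl-7-(prop-1-en-2-yl)-8,9-[(1,1,3,3-tetraisopropyldisiloxane-1,3-diyl)bis(oxy)]cyclodecan-3-ol
Conditions: mCPBA (1.1 equiv), NaHCO3, CH2Cl2, −20 °C
Reagents that add atoms: 3-chloroperoxybenzoic acid, OOC(=O)c1cccc(Cl)c1
Why: Hydrogen-bonded delivery from the free C3 hydroxyl (Henbest-type directed peracid epoxidation), on the conformer that avoids A(1,3) strain in the Z-allylic alcohol, should give the trans (threo) epoxy alcohol as peracids do with medium-ring cis-cycloalkenols, and the hydroxyl-activated trisubstituted alkene should react before the isopropenyl group.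

Step 16
Reactants: 19 (1R,3S,4R,5S,7R,8S,9S,10R)-1,10:4,5-diepoxy-4,10-dimethyl-7-(prop-1-en-2-yl)-8,9-[(1,1,3,3-tetraisopropyldisiloxane-1,3-diyl)bis(oxy)]cyclodecan-3-ol; 20 angelic acid
Product: 21 (1R,3S,4S,5S,7R,8S,9S,10R)-1,10:4,5-diepoxy-4,10-dimethyl-7-(prop-1-en-2-yl)-8,9-[(1,1,3,3-tetraisopropyldisiloxane-1,3-diyl)bis(oxy)]cyclodecan-3-yl (2Z)-2-methylbut-2-enoate
Conditions: 20, 2,4,6-trichlorobenzoyl chloride, Et3N, toluene, rt; then 19, toluene, 75 °C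
Reagents that add atoms: none
Why: Acylation of the only free hydroxyl by the preformed mixed anhydride without a nucleophilic catalyst (Yamaguchi-type esterification) should install the angelate without Z-to-E isomerisation.

Step 17
Reactants: 21 (1R,3S,4S,5S,7R,8S,9S,10R)-1,10:4,5-diepoxy-4,10-dimethyl-7-(prop-1-en-2-yl)-8,9-[(1,1,3,3-tetraisopropyldisiloxane-1,3-diyl)bis(oxy)]cyclodecan-3-yl (2Z)-2-methylbut-2-enoate
Product: 22 (1R,3S,4S,5S,7R,8S,9S,10S)-1,10:4,5-diepoxy-8,9-dihydroxy-4,10-dimethyl-7-(prop-1-en-2-yl)cyclodecan-3-yl (2Z)-2-methylbut-2-enoate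
Conditions: Bu4NF, AcOH (1:1), THF, 0 °C to rt
Reagents that add atoms: none
Why: Fluoride buffered with acetic acid cleaves the disiloxane bridge (silyl ether cleavage) under near-neutral conditions that should spare both epoxides and the ester and prevent epoxide migration through free alkoxides.

Step 18
Reactants: 22 (1R,3S,4S,5S,7R,8S,9S,10S)-1,10:4,5-diepoxy-8,9-dihydroxy-4,10-dimethyl-7-(prop-1-en-2-yl)cyclodecan-3-yl (2Z)-2-methylbut-2-enoate
Product: 23 (1R,3S,4S,5S,7R,8S,9S,10S)-8-(acetyloxy)-1,10:4,5-diepoxy-9-hydroxy-4,10-dimethyl-7-(prop-1-en-2-yl)cyclodecan-3-yl (2Z)-2-methylbut-2-enoate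
Conditions: Ac2O (1.05 equiv), pyridine, CH2Cl2, −20 °C
Reagents that add atoms: acetic anhydride, CC(=O)OC(C)=O
Why: C8–OH lies between two methine carbons whereas C9–OH sits next to the fully substituted epoxide carbon C10, so one equivalent of Ac2O at low temperature should acylate O8 (sterically controlled acylation).

Step 19
Reactants: 23 (1R,3S,4S,5S,7R,8S,9S,10S)-8-(acetyloxy)-1,10:4,5-diepoxy-9-hydroxy-4,10-dimethyl-7-(prop-1-en-2-yl)cyclodecan-3-yl (2Z)-2-methylbut-2-enoate; 20 angelic acid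
Product: 24 (1R,3S,4S,5S,7R,8S,9S,10R)-8-(acetyloxy)-1,10:4,5-diepoxy-4,10-dimethyl-7-(prop-1-en-2-yl)cyclodecane-3,9-diyl bis[(2Z)-2-methylbut-2-enoate] (target)
Conditions: 20, 2,4,6-trichlorobenzoyl chloride, Et3N, toluene, rt; then 23, toluene, 75 °C
Reagents that add atoms: none
Why: The same mixed-anhydride esterification should acylate the remaining hindered C9 hydroxyl under weakly basic conditions that avoid acetyl migration from O8 and angelate isomerisation, giving the target.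

**Compound list**

1 | (S)-carvone, (5S)-2-methyl-5-(prop-1-en-2-yl)cyclohex-2-en-1-one | CC1=CC[C@@H](CC1=O)C(C)=C | starting material
2 | (5R,6R)-6-hydroxy-2-methyl-5-(prop-1-en-2-yl)cyclohex-2-en-1-one | CC1=CC[C@@H]([C@@H](O)C1=O)C(C)=C | intermediate
3 | methyl (2Z,5R)-5-formyl-2,6-dimethylhepta-2,6-dienoate | COC(=O)/C(C)=C\C[C@@H](C=O)C(C)=C | intermediate
4 | hydroxyacetone (1-hydroxypropan-2-one) | CC(=O)CO | starting material
5 | methyl (2Z,5R,6S,7S)-6,7-dihydroxy-2-methyl-8-oxo-5-(prop-1-en-2-yl)non-2-enoate | COC(=O)/C(C)=C\C[C@@H]([C@H](O)[C@H](O)C(C)=O)C(C)=C | intermediate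
6 | methyl (2Z,5R)-5-[(6S,7S)-7-acetyl-2,2,4,4-tetra(propan-2-yl)-1,3,5,2,4-trioxadisilepan-6-yl]-2,6-dimethylhepta-2,6-dienoate | COC(=O)/C(C)=C\C[C@@H]([C@@H]1O[Si](C(C)C)(C(C)C)O[Si](C(C)C)(C(C)C)O[C@@H]1C(C)=O)C(C)=C | intermediate
7 | β-hydroxysilane: 6 with the acetyl group replaced by (2S)-1-[dimethyl(propan-2-yloxy)silyl]-2-hydroxypropan-2-yl | COC(=O)/C(C)=C\C[C@@H]([C@@H]1O[Si](C(C)C)(C(C)C)O[Si](C(C)C)(C(C)C)O[C@@H]1[C@](C)(O)C[Si](C)(C)OC(C)C)C(C)=C | intermediate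
8 | methyl (2Z,5R)-5-{(6S,7S)-7-[(2R)-1,2-dihydroxypropan-2-yl]-2,2,4,4-tetra(propan-2-yl)-1,3,5,2,4-trioxadisilepan-6-yl}-2,6-dimethylhepta-2,6-dienoate | COC(=O)/C(C)=C\C[C@@H]([C@@H]1O[Si](C(C)C)(C(C)C)O[Si](C(C)C)(C(C)C)O[C@@H]1[C@](C)(O)CO)C(C)=C | intermediate
9 | methyl (2Z,5R)-5-{(6S,7S)-7-[(4R)-2-(4-methoxyphenyl)-4-methyl-1,3-dioxolan-4-yl]-2,2,4,4-tetra(propan-2-yl)-1,3,5,2,4-trioxadisilepan-6-yl}-2,6-dimethylhepta-2,6-dienoate (both acetal epimers) | COC(=O)/C(C)=C\C[C@@H]([C@@H]1O[Si](C(C)C)(C(C)C)O[Si](C(C)C)(C(C)C)O[C@@H]1[C@@]1(C)COC(c2ccc(OC)cc2)O1)C(C)=C | intermediate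
10 | (2Z,5R)-5-{(6S,7S)-7-[(2R)-1-hydroxy-2-[(4-methoxyphenyl)methoxy]propan-2-yl]-2,2,4,4-tetra(propan-2-yl)-1,3,5,2,4-trioxadisilepan-6-yl}-2,6-dimethylhepta-2,6-dien-1-ol | OC/C(C)=C\C[C@@H]([C@@H]1O[Si](C(C)C)(C(C)C)O[Si](C(C)C)(C(C)C)O[C@@H]1[C@@](C)(CO)OCc1ccc(OC)cc1)C(C)=C | intermediate
11 | (2Z,5R)-5-{(6S,7S)-7-[(2R)-1-hydroxy-2-[(4-methoxyphenyl)methoxy]propan-2-yl]-2,2,4,4-tetra(propan-2-yl)-1,3,5,2,4-trioxadisilepan-6-yl}-2,6-dimethylhepta-2,6-dienal | O=C/C(C)=C\C[C@@H]([C@@H]1O[Si](C(C)C)(C(C)C)O[Si](C(C)C)(C(C)C)O[C@@H]1[C@@](C)(CO)OCc1ccc(OC)cc1)C(C)=C | intermediate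
12 | (3Z,6R)-1-bromo-6-{(6S,7S)-7-[(2R)-1-hydroxy-2-[(4-methoxyphenyl)methoxy]propan-2-yl]-2,2,4,4-tetra(propan-2-yl)-1,3,5,2,4-trioxadisilepan-6-yl}-3,7-dimethylocta-3,7-dien-2-ol (both C2 epimers) | OC(CBr)/C(C)=C\C[C@@H]([C@@H]1O[Si](C(C)C)(C(C)C)O[Si](C(C)C)(C(C)C)O[C@@H]1[C@@](C)(CO)OCc1ccc(OC)cc1)C(C)=C | intermediate
13 | (2S)-2-{(6S,7S)-6-[(3R,5Z)-8-bromo-2,6-dimethyl-7-oxoocta-1,5-dien-3-yl]-2,2,4,4-tetra(propan-2-yl)-1,3,5,2,4-trioxadisilepan-7-yl}-2-[(4-methoxyphenyl)methoxy]propanal | O=C(CBr)/C(C)=C\C[C@@H]([C@@H]1O[Si](C(C)C)(C(C)C)O[Si](C(C)C)(C(C)C)O[C@@H]1[C@@](C)(C=O)OCc1ccc(OC)cc1)C(C)=C | intermediate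
14 | (1S,4Z,7R,8S,9S,10R)-1-hydroxy-10-[(4-methoxyphenyl)methoxy]-4,10-dimethyl-7-(prop-1-en-2-yl)-8,9-[(1,1,3,3-tetraisopropyldisiloxane-1,3-diyl)bis(oxy)]cyclodec-4-en-3-one (ring locants as in the plan) | C=C(C)[C@H]1C/C=C(C)\C(=O)C[C@H](O)[C@@](C)(OCc2ccc(OC)cc2)[C@H]2O[Si](C(C)C)(C(C)C)O[Si](C(C)C)(C(C)C)O[C@@H]12 | intermediate
15 | (1S,3S,4Z,7R,8S,9S,10R)-10-[(4-methoxyphenyl)methoxy]-4,10-dimethyl-7-(prop-1-en-2-yl)-8,9-[(1,1,3,3-tetraisopropyldisiloxane-1,3-diyl)bis(oxy)]cyclodec-4-ene-1,3-diol | C=C(C)[C@H]1C/C=C(C)\[C@@H](O)C[C@H](O)[C@@](C)(OCc2ccc(OC)cc2)[C@H]2O[Si](C(C)C)(C(C)C)O[Si](C(C)C)(C(C)C)O[C@@H]12 | intermediate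
16 | (1S,3S,4Z,7R,8S,9S,10R)-4,10-dimethyl-7-(prop-1-en-2-yl)-8,9-[(1,1,3,3-tetraisopropyldisiloxane-1,3-diyl)bis(oxy)]cyclodec-4-ene-1,3,10-triol | C=C(C)[C@H]1C/C=C(C)\[C@@H](O)C[C@H](O)[C@@](C)(O)[C@H]2O[Si](C(C)C)(C(C)C)O[Si](C(C)C)(C(C)C)O[C@@H]12 | intermediate
17 | 1-O-(4-methylbenzenesulfonyl) derivative of 16 (C3 and C10 hydroxyls free) | C=C(C)[C@H]1C/C=C(C)\[C@@H](O)C[C@H](OS(=O)(=O)c2ccc(C)cc2)[C@@](C)(O)[C@H]2O[Si](C(C)C)(C(C)C)O[Si](C(C)C)(C(C)C)O[C@@H]12 | intermediate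
18 | (1R,3S,4Z,7R,8S,9S,10R)-1,10-epoxy-4,10-dimethyl-7-(prop-1-en-2-yl)-8,9-[(1,1,3,3-tetraisopropyldisiloxane-1,3-diyl)bis(oxy)]cyclodec-4-en-3-ol | C=C(C)[C@H]1C/C=C(C)\[C@@H](O)C[C@H]2O[C@@]2(C)[C@H]2O[Si](C(C)C)(C(C)C)O[Si](C(C)C)(C(C)C)O[C@@H]12 | intermediate
19 | (1R,3S,4R,5S,7R,8S,9S,10R)-1,10:4,5-diepoxy-4,10-dimethyl-7-(prop-1-en-2-yl)-8,9-[(1,1,3,3-tetraisopropyldisiloxane-1,3-diyl)bis(oxy)]cyclodecan-3-ol | C=C(C)[C@H]1C[C@@H]2O[C@]2(C)[C@@H](O)C[C@H]2O[C@@]2(C)[C@H]2O[Si](C(C)C)(C(C)C)O[Si](C(C)C)(C(C)C)O[C@@H]12 | intermediate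
20 | angelic acid, (2Z)-2-methylbut-2-enoic acid | C/C=C(/C)C(=O)O | starting material
21 | (1R,3S,4S,5S,7R,8S,9S,10R)-1,10:4,5-diepoxy-4,10-dimethyl-7-(prop-1-en-2-yl)-8,9-[(1,1,3,3-tetraisopropyldisiloxane-1,3-diyl)bis(oxy)]cyclodecan-3-yl (2Z)-2-methylbut-2-enoate | C=C(C)[C@H]1C[C@@H]2O[C@]2(C)[C@@H](OC(=O)/C(C)=C\C)C[C@H]2O[C@@]2(C)[C@H]2O[Si](C(C)C)(C(C)C)O[Si](C(C)C)(C(C)C)O[C@@H]12 | intermediate
22 | (1R,3S,4S,5S,7R,8S,9S,10S)-1,10:4,5-diepoxy-8,9-dihydroxy-4,10-dimethyl-7-(prop-1-en-2-yl)cyclodecan-3-yl (2Z)-2-methylbut-2-enoate | C=C(C)[C@H]1C[C@@H]2O[C@]2(C)[C@@H](OC(=O)/C(C)=C\C)C[C@H]2O[C@@]2(C)[C@@H](O)[C@H]1O | intermediate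
23 | (1R,3S,4S,5S,7R,8S,9S,10S)-8-(acetyloxy)-1,10:4,5-diepoxy-9-hydroxy-4,10-dimethyl-7-(prop-1-en-2-yl)cyclodecan-3-yl (2Z)-2-methylbut-2-enoate | C=C(C)[C@H]1C[C@@H]2O[C@]2(C)[C@@H](OC(=O)/C(C)=C\C)C[C@H]2O[C@@]2(C)[C@@H](O)[C@H]1OC(C)=O | intermediate
24 | (1R,3S,4S,5S,7R,8S,9S,10R)-8-(acetyloxy)-1,10:4,5-diepoxy-4,10-dimethyl-7-(prop-1-en-2-yl)cyclodecane-3,9-diyl bis[(2Z)-2-methylbut-2-enoate] | C=C(C)[C@H]1C[C@@H]2O[C@]2(C)[C@@H](OC(=O)/C(C)=C\C)C[C@H]2O[C@@]2(C)[C@@H](OC(=O)/C(C)=C\C)[C@H]1OC(C)=O | target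

**Totals and risks**

Total step count: 19. Longest linear sequence: 19 steps (from 1).

Steps most likely to fail:

Step 11 (ring closure). What may go wrong: intermolecular coupling to dimers, pinacol-type coupling at the aldehyde, or loss of chelate control at C1. The fallback replaces the reductive samarium enolate by a Lewis-acid-templated closure of a preformed silyl dienol ether. It sets out from 11: MeMgBr (THF, −78 °C) should give the secondary allylic alcohol F1; Dess–Martin oxidation of both hydroxyls should give the methyl ketone aldehyde F2; Me3SiOTf/Et3N should give the silyl dienol ether F3; MgBr2·OEt2 in CH2Cl2 at high dilution (−78 to 0 °C) should then close the ring by a chelation-controlled Mukaiyama aldol addition and, after hydrolytic work-up, come back to the route at 14.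

Step 3 (aldol). What may go wrong: epimerisation at C7 or migration of the isopropenyl double bond into conjugation through iminium/enamine formation of the α-branched aldehyde, or mismatched double diastereoselection. The fallback is a neutral, reagent-controlled allylboration. It sets out from 3: the diisopropyl tartrate ester of (E)-[3-(cyclohexyloxydimethylsilyl)prop-2-en-1-yl]boronic acid (toluene, −78 °C, molecular sieves) should give the anti β-hydroxy allylsilane F4; H2O2/KF/KHCO3 should give the anti diol with a terminal vinyl group F5; (i-Pr2SiCl)2O/imidazole should give the disiloxane F6; Wacker oxidation of the terminal vinyl group (PdCl2, CuCl, O2, DMF/H2O) should come back to the route at 6.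

Step 5 (C10 centre). What may go wrong: poor facial selectivity at the ketone (erosion of Felkin–Anh control by partial chelation) or competing attack on the ester. The fallback sets C10 by a hydroxyl-directed epoxidation instead of a carbonyl addition. It sets out from 5: methylenation of the ketone (Zn, CH2Br2, TiCl4) should give the 2-methylallylic alcohol F7; VO(acac)2/t-BuOOH, directed by C9–OH and governed by A(1,2) strain, should give the erythro terminal epoxide F8; (i-Pr2SiCl)2O/imidazole should give the disiloxane F9; CsOAc (DMF, 60 °C) should open the epoxide at its CH2 carbon to the primary acetate F10; K2CO3/MeOH should then come back to the route at 8.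

Further compounds

F1 | step 11 | (3Z,6R)-6-{(6S,7S)-7-[(2R)-1-hydroxy-2-[(4-methoxyphenyl)methoxy]propan-2-yl]-2,2,4,4-tetra(propan-2-yl)-1,3,5,2,4-trioxadisilepan-6-yl}-3,7-dimethylocta-3,7-dien-2-ol (both C2 epimers) | CC(O)/C(C)=C\C[C@@H]([C@@H]1O[Si](C(C)C)(C(C)C)O[Si](C(C)C)(C(C)C)O[C@@H]1[C@@](C)(CO)OCc1ccc(OC)cc1)C(C)=C
F2 | step 11 | (2S)-2-{(6S,7S)-6-[(3R,5Z)-2,6-dimethyl-7-oxoocta-1,5-dien-3-yl]-2,2,4,4-tetra(propan-2-yl)-1,3,5,2,4-trioxadisilepan-7-yl}-2-[(4-methoxyphenyl)methoxy]propanal | CC(=O)/C(C)=C\C[C@@H]([C@@H]1O[Si](C(C)C)(C(C)C)O[Si](C(C)C)(C(C)C)O[C@@H]1[C@@](C)(C=O)OCc1ccc(OC)cc1)C(C)=C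
F3 | step 11 | (2S)-2-{(6S,7S)-6-[(3R,5Z)-2,6-dimethyl-7-(trimethylsilyloxy)octa-1,5,7-trien-3-yl]-2,2,4,4-tetra(propan-2-yl)-1,3,5,2,4-trioxadisilepan-7-yl}-2-[(4-methoxyphenyl)methoxy]propanal | C=C(O[Si](C)(C)C)/C(C)=C\C[C@@H]([C@@H]1O[Si](C(C)C)(C(C)C)O[Si](C(C)C)(C(C)C)O[C@@H]1[C@@](C)(C=O)OCc1ccc(OC)cc1)C(C)=C
F4 | step 3 | methyl (2Z,5R,6S,7R)-7-[(cyclohexyloxy)dimethylsilyl]-6-hydroxy-2-methyl-5-(prop-1-en-2-yl)nona-2,8-dienoate | COC(=O)/C(C)=C\C[C@@H]([C@H](O)[C@H]([Si](C)(C)OC1CCCCC1)C=C)C(C)=C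
F5 | step 3 | methyl (2Z,5R,6S,7R)-6,7-dihydroxy-2-methyl-5-(prop-1-en-2-yl)nona-2,8-dienoate | COC(=O)/C(C)=C\C[C@@H]([C@H](O)[C@H](O)C=C)C(C)=C
F6 | step 3 | methyl (2Z,5R)-5-[(6S,7R)-7-ethenyl-2,2,4,4-tetra(propan-2-yl)-1,3,5,2,4-trioxadisilepan-6-yl]-2,6-dimethylhepta-2,6-dienoate | COC(=O)/C(C)=C\C[C@@H]([C@@H]1O[Si](C(C)C)(C(C)C)O[Si](C(C)C)(C(C)C)O[C@@H]1C=C)C(C)=C
F7 | step 5 | methyl (2Z,5R,6S,7R)-6,7-dihydroxy-2,8-dimethyl-5-(prop-1-en-2-yl)nona-2,8-dienoate | COC(=O)/C(C)=C\C[C@@H]([C@H](O)[C@H](O)C(C)=C)C(C)=C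
F8 | step 5 | methyl (2Z,5R,6S,7S)-6,7-dihydroxy-2-methyl-7-[(2R)-2-methyloxiran-2-yl]-5-(prop-1-en-2-yl)hept-2-enoate | COC(=O)/C(C)=C\C[C@@H]([C@H](O)[C@H](O)[C@@]1(C)CO1)C(C)=C
F9 | step 5 | methyl (2Z,5R)-2,6-dimethyl-5-{(6S,7S)-7-[(2R)-2-methyloxiran-2-yl]-2,2,4,4-tetra(propan-2-yl)-1,3,5,2,4-trioxadisilepan-6-yl}hepta-2,6-dienoate | COC(=O)/C(C)=C\C[C@@H]([C@@H]1O[Si](C(C)C)(C(C)C)O[Si](C(C)C)(C(C)C)O[C@@H]1[C@@]1(C)CO1)C(C)=C
F10 | step 5 | methyl (2Z,5R)-5-{(6S,7S)-7-[(2R)-1-(acetyloxy)-2-hydroxypropan-2-yl]-2,2,4,4-tetra(propan-2-yl)-1,3,5,2,4-trioxadisilepan-6-yl}-2,6-dimethylhepta-2,6-dienoate | COC(=O)/C(C)=C\C[C@@H]([C@@H]1O[Si](C(C)C)(C(C)C)O[Si](C(C)C)(C(C)C)O[C@@H]1[C@](C)(O)COC(C)=O)C(C)=C
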